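**Plan**

- Retrosynthetic cuts: first the two C–O bonds at the spiro acylal carbon, giving a caged hydroxy acid and a prenylated hydroxy-chromenequinone; then the tetrahydrofuran C–O bond and the C–prenyl bond at the ether carbon; last the two C–C bonds that tie the enoate bridge to the bridgeheads.
- Enabling feature: the CH=C(CO2R) bridge of the bicyclo[2.2.2]octenone spans two bridgehead carbons that both carry oxygen, and the cage ketone sits beside one of them. This is the imprint of an alkynoate added across a 1,2,4-trioxygenated cyclohexa-1,3-diene whose 2-methoxy carbon is the latent ketone.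
- Forward order: a cyclohexenone is taken to the diene; the Diels–Alder reaction closes the bicyclooctadiene; the ketone is unmasked and prenylated and the tetrahydrofuran is closed oxidatively. The 2H-pyran of the quinone partner comes from a Knoevenagel/electrocyclisation; acylation, oxygen transposition and spirolactonisation close the 1,3-dioxin-4-one last.
- Stereochemistry: one rhodium/BINAP conjugate addition sets the arm-bearing carbon; this centre steers the face of the cycloaddition (both bridgeheads); the tether fixes the ether carbon; the spiro carbon and its neighbouring CH are left to thermodynamic control.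

Key step: step 7

Assumption: (S)-BINAP selects the same enone face as with cyclohex-2-enone, and the target configuration at the spiro carbon and the adjacent prenyl-bearing CH is the thermodynamically preferred one for the reversible closure in step 19.

**Route**

Step 1
Reactants: 1 4,4-dimethoxycyclohexa-2,5-dien-1-one; 2 potassium isopropenyltrifluoroborate
Product: 3 (5S)-4,4-dimethoxy-5-(prop-1-en-2-yl)cyclohex-2-en-1-one
Conditions: [Rh(cod)2]BF4 (3 mol %), (S)-BINAP (3.3 mol %), Et3N, toluene/H2O 10:1, 50 °C, 1.1 equiv of 2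
Reagents that add atoms: none
Why: Hayashi–Miyaura asymmetric 1,4-addition, in which the alkenylrhodium species adds to one enantioface of the achiral dienone; the (S)-ligand should give the (S)-ketone by analogy with cyclohex-2-enone, and the cross-conjugated dienone should react faster than the enone product, so mono-addition is expected.

Step 2
Reactants: 3 (5S)-4,4-dimethoxy-5-(prop-1-en-2-yl)cyclohex-2-en-1-one
Product: 5 (5S)-2-hydroxy-5-(2-hydroxypropan-2-yl)-4,4-dimethoxycyclohexan-1-one (C2 epimers), via bis-hydroperoxide 4 (not isolated)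
Conditions: Mn(dpm)3 (5 mol %; dpm = dipivaloylmethanate), PhSiH3, O2 (1 atm), i-PrOH/CH2Cl2, 0 °C to 23 °C; then P(OEt)3
Reagents that add atoms: dioxygen, O=O
Why: Mukaiyama-type hydrogen-atom-transfer oxygenation, in which the manganese hydride delivers H• to the CH2 terminus of the isopropenyl group and to the β-carbon of the enone, the tertiary and α-keto radicals capture O2 and the phosphite reduces the hydroperoxides, so Markovnikov hydration and enone α-hydroxylation occur together; the C2 carbinol centre is uncontrolled and is erased in step 6.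

Step 3
Reactants: 5 (5S)-2-hydroxy-5-(2-hydroxypropan-2-yl)-4,4-dimethoxycyclohexan-1-one
Product: 6 (5S)-5-(2-hydroxypropan-2-yl)-2,4,4-trimethoxycyclohexan-1-one
Conditions: MeI, Ag2O, 4 Å molecular sieves, CH2Cl2, 23 °C, dark
Reagents that add atoms: iodomethane, CI
Why: Purdie methylation, which under neutral conditions methylates the secondary α-ketol hydroxyl, leaves the hindered tertiary hydroxyl and provides no base strong enough to shift the α-ketol.

Step 4
Reactants: 6 (5S)-5-(2-hydroxypropan-2-yl)-2,4,4-trimethoxycyclohexan-1-one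
Product: 7 (5S)-2,4,4-trimethoxy-5-[2-(triethylsilyloxy)propan-2-yl]cyclohexan-1-one
Conditions: Et3SiOTf, 2,6-lutidine, CH2Cl2, −78 °C to 0 °C
Reagents that add atoms: triethylsilyl trifluoromethanesulfonate, CC[Si](CC)(CC)OS(=O)(=O)C(F)(F)F
Why: O-silylation with a silyl triflate and a hindered pyridine base protects even a tertiary alcohol without enolising the ketone; triethylsilyl is chosen to survive step 5 yet to be removable beside the tert-butyldimethylsilyl ethers in step 8.

Step 5
Reactants: 7 (5S)-2,4,4-trimethoxy-5-[2-(triethylsilyloxy)propan-2-yl]cyclohexan-1-one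
Product: 8 (5S)-2-methoxy-5-[2-(triethylsilyloxy)propan-2-yl]cyclohexane-1,4-dione (C2 epimers)
Conditions: PPTS (cat.), acetone/H2O 10:1, 23 °C; used at once
Reagents that add atoms: water, O
Why: Acid-catalysed ketal hydrolysis, in which the dimethyl ketal is far more labile than the tertiary silyl ether; the mild acid should neither enolise the new ketone toward C5 (which would erode the stereocentre) nor eliminate methanol from the β-methoxy ketone.

Step 6
Reactants: 8 (5S)-2-methoxy-5-[2-(triethylsilyloxy)propan-2-yl]cyclohexane-1,4-dione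
Product: 9 (5S)-1,4-bis(tert-butyldimethylsilyloxy)-2-methoxy-5-[2-(triethylsilyloxy)propan-2-yl]cyclohexa-1,3-diene
Conditions: t-BuMe2SiOTf (2.5 equiv), Et3N (5 equiv), CH2Cl2, 0 °C to 23 °C
Reagents that add atoms: tert-butyldimethylsilyl trifluoromethanesulfonate, CC(C)(C)[Si](C)(C)OS(=O)(=O)C(F)(F)F
Why: Soft enolisation (O-silylation, then deprotonation by Et3N), in which the C4 carbonyl enolises toward C3H2 because C5–H is shielded by the quaternary arm, and the C1 carbonyl then loses C2–H, which is α to the carbonyl and allylic to the first enol ether, giving the conjugated diene; the methoxy-bearing centre disappears and C5 is untouched.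

Step 7
Reactants: 9 (5S)-1,4-bis(tert-butyldimethylsilyloxy)-2-methoxy-5-[2-(triethylsilyloxy)propan-2-yl]cyclohexa-1,3-diene; 10 methyl propiolate
Product: 11 methyl 1,4-bis(tert-butyldimethylsilyloxy)-5-methoxy-7-[2-(triethylsilyloxy)propan-2-yl]bicyclo[2.2.2]octa-2,5-diene-2-carboxylate (arm on C7 syn to the C5=C6 enol ether bridge; configuration as in the SMILES)
Conditions: 10 (3 equiv), BHT (cat.), toluene, 80 °C, sealed tube, argon
Reagents that add atoms: none
Why: A thermal, concerted but asynchronous normal-demand [4+2] cycloaddition between the electron-rich diene and the alkynoate; the closest known reactions are Diels–Alder additions of 1,4-bis(silyloxy)- and 2-alkoxycyclohexa-1,3-dienes to propiolates, which give bicyclo[2.2.2]octadienes. The one new six-membered ring closes by the cycloaddition itself, both σ-bonds (C1 to the propiolate β-carbon, C4 to the ester-bearing carbon) forming suprafacially on each partner. The two new stereocentres are the bridgeheads; they are created together and their configuration follows from the diene face attacked, which is controlled by the existing (S) centre, whose bulky CMe2OSiEt3 arm forces approach from the opposite face and so ends syn to the enol ether bridge. The step needs regioselectivity (ester carbon bonded to the terminus next to the arm-bearing carbon); it is secured by the 2-methoxy group, which gives the terminus beside it the larger HOMO coefficient while the effects of the two terminal silyloxy groups cancel, so that this terminus bonds to the propiolate β-carbon. The temperature is held at 80 °C to stay below Alder–Rickert loss of the saturated bridge.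

Step 8
Reactants: 11 methyl 1,4-bis(tert-butyldimethylsilyloxy)-5-methoxy-7-[2-(triethylsilyloxy)propan-2-yl]bicyclo[2.2.2]octa-2,5-diene-2-carboxylate
Product: 12 methyl 1,4-bis(tert-butyldimethylsilyloxy)-7-(2-hydroxypropan-2-yl)-5-oxobicyclo[2.2.2]oct-2-ene-2-carboxylate
Conditions: 1 M HCl, THF, 0 °C to 23 °C
Reagents that add atoms: water, O
Why: Enol ether hydrolysis (C-protonation, hydration, loss of methanol) with acid cleavage of the tertiary triethylsilyl ether; the bridgehead tert-butyldimethylsilyl ethers are hindered and much slower to hydrolyse, and a hemiketal between the freed carbinol and the new ketone would be a strained twistane-type ring.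

Step 9
Reactants: 12 methyl 1,4-bis(tert-butyldimethylsilyloxy)-7-(2-hydroxypropan-2-yl)-5-oxobicyclo[2.2.2]oct-2-ene-2-carboxylate; 13 prenyl bromide (1-bromo-3-methylbut-2-ene)
Product: 14 methyl 1,4-bis(tert-butyldimethylsilyloxy)-7-(2-hydroxypropan-2-yl)-6-(3-methylbut-2-en-1-yl)-5-oxobicyclo[2.2.2]oct-2-ene-2-carboxylate (C6 epimers)
Conditions: LiN(SiMe3)2 (2.2 equiv), THF/DMPU, −78 °C; 13, −78 °C to −20 °C; aq. NH4Cl
Reagents that add atoms: none
Why: Enolate alkylation (SN2 on the allylic bromide) of the alkoxide–enolate dianion at the only enolisable position, the other α-carbon being a bridgehead; the prenyl group must go in now because after ether closure this carbon is a ring-fusion atom whose enolate would be an anti-Bredt alkene, and the epimer ratio is irrelevant because the centre is planarised in step 10.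

Step 10
Reactants: 14 methyl 1,4-bis(tert-butyldimethylsilyloxy)-7-(2-hydroxypropan-2-yl)-6-(3-methylbut-2-en-1-yl)-5-oxobicyclo[2.2.2]oct-2-ene-2-carboxylate
Product: 15 methyl 1,4-bis(tert-butyldimethylsilyloxy)-6-(3-methylbut-2-en-1-yl)-5-(trimethylsilyloxy)-7-[2-(trimethylsilyloxy)propan-2-yl]bicyclo[2.2.2]octa-2,5-diene-2-carboxylate
Conditions: KN(SiMe3)2 (2.5 equiv), Me3SiCl (3 equiv), THF, −78 °C to 0 °C; non-aqueous work-up
Reagents that add atoms: chlorotrimethylsilane, C[Si](C)(C)Cl
Why: Enolate formation at the single remaining α-hydrogen and O-silylation, which also caps the carbinol, gives the tetrasubstituted silyl enol ether and re-planarises the prenyl-bearing carbon.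

Step 11
Reactants: 15 methyl 1,4-bis(tert-butyldimethylsilyloxy)-6-(3-methylbut-2-en-1-yl)-5-(trimethylsilyloxy)-7-[2-(trimethylsilyloxy)propan-2-yl]bicyclo[2.2.2]octa-2,5-diene-2-carboxylate
Product: 16 methyl 1,7-bis(tert-butyldimethylsilyloxy)-5,5-dimethyl-3-(3-methylbut-2-en-1-yl)-2-oxo-4-oxatricyclo[4.3.1.0^3,7]dec-8-ene-8-carboxylate
Conditions: PhIO, BF3·OEt2, CH2Cl2, −78 °C to −40 °C
Reagents that add atoms: none
Why: Umpolung α-oxygenation of a silyl enol ether with trivalent iodine, in which the enol ether attacks the activated iodosylbenzene and the α-carbon, now electrophilic with iodobenzene as leaving group, is captured by the neighbouring silyl ether oxygen in a 5-exo-tet closure; the oxygen can reach this carbon only from the face of the carbinol arm, so the new quaternary centre carries the ether oxygen syn to the arm and the prenyl group toward the enoate bridge.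

Step 12
Reactants: 16 methyl 1,7-bis(tert-butyldimethylsilyloxy)-5,5-dimethyl-3-(3-methylbut-2-en-1-yl)-2-oxo-4-oxatricyclo[4.3.1.0^3,7]dec-8-ene-8-carboxylate
Product: 17 1,7-bis(tert-butyldimethylsilyloxy)-5,5-dimethyl-3-(3-methylbut-2-en-1-yl)-2-oxo-4-oxatricyclo[4.3.1.0^3,7]dec-8-ene-8-carboxylic acid
Conditions: LiOH·H2O, THF/MeOH/H2O, 40 °C; then 1 M HCl to pH 3, 0 °C
Reagents that add atoms: lithium hydroxide, [Li+].[OH-]
Why: Saponification (acyl–oxygen cleavage) of the conjugated methyl ester; the ketone is non-enolisable and both bridgehead hydroxyls are still silylated, so no α-ketol or retro-aldol pathway is open to base.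

Step 13
Reactants: 17 1,7-bis(tert-butyldimethylsilyloxy)-5,5-dimethyl-3-(3-methylbut-2-en-1-yl)-2-oxo-4-oxatricyclo[4.3.1.0^3,7]dec-8-ene-8-carboxylic acid
Product: 18 1,7-dihydroxy-5,5-dimethyl-3-(3-methylbut-2-en-1-yl)-2-oxo-4-oxatricyclo[4.3.1.0^3,7]dec-8-ene-8-carboxylic acid
Conditions: HF·pyridine, pyridine, THF, 0 °C to 23 °C
Reagents that add atoms: none
Why: Fluoride-driven Si–O cleavage under mildly acidic conditions; the liberated β-hydroxy ketone should resist retro-aldol cleavage because the bond that would break lies in the plane of the carbonyl group within the rigid cage, and the absence of base avoids an α-ketol shift at the other bridgehead.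

Step 14
Reactants: 19 2,6-dimethoxy-1,4-benzoquinone
Product: 20 2-hydroxy-6-methoxy-1,4-benzoquinone
Conditions: NaOH (1.1 equiv), H2O/THF, 0 °C to 23 °C; then 1 M HCl
Reagents that add atoms: sodium hydroxide, [Na+].[OH-]
Why: Hydrolysis of a vinylogous ester by conjugate addition–elimination of hydroxide; the product forms as its anion, which deactivates the ring toward loss of the second methoxy group.

Step 15
Reactants: 20 2-hydroxy-6-methoxy-1,4-benzoquinone; 21 3-methylbut-2-enal
Product: 23 7-methoxy-2,2-dimethyl-2H-chromene-5,8-dione, via oxatriene 22 (not isolated)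
Conditions: ethylenediammonium diacetate (10 mol %), toluene, 80 °C
Reagents that add atoms: none
Why: Knoevenagel condensation at the nucleophilic ring carbon of the hydroxyquinone followed by oxa-6π-electrocyclisation of the 1-oxatriene closes the 2H-pyran; closure onto the oxygen that keeps the para-quinone is the usual outcome for 2-hydroxy-1,4-quinones.

Step 16
Reactants: 23 7-methoxy-2,2-dimethyl-2H-chromene-5,8-dione
Product: 24 7-hydroxy-2,2-dimethyl-2H-chromene-5,8-dione
Conditions: NaOH (1.1 equiv), H2O/THF, 0 °C; then 1 M HCl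
Reagents that add atoms: sodium hydroxide, [Na+].[OH-]
Why: Vinylogous ester hydrolysis as in step 14; hydroxide attacks the methoxy-bearing C7, which is less substituted than the pyran ring-fusion carbon, where addition would in any case be reversible.

Step 17
Reactants: 24 7-hydroxy-2,2-dimethyl-2H-chromene-5,8-dione; 13 prenyl bromide
Product: 25 7-hydroxy-2,2-dimethyl-6-(3-methylbut-2-en-1-yl)-2H-chromene-5,8-dione
Conditions: LiH, DMSO, 23 °C; then 13, 23 °C to 45 °C
Reagents that add atoms: none
Why: C-Alkylation of the ambident hydroxyquinone anion at the carbon between the enolic oxygen and the C5 carbonyl (lapachol-type prenylation); the lithium counter-ion in DMSO is used to favour attack through carbon over oxygen.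

Step 18
Reactants: 18 1,7-dihydroxy-5,5-dimethyl-3-(3-methylbut-2-en-1-yl)-2-oxo-4-oxatricyclo[4.3.1.0^3,7]dec-8-ene-8-carboxylic acid; 25 7-hydroxy-2,2-dimethyl-6-(3-methylbut-2-en-1-yl)-2H-chromene-5,8-dione
Product: 26 2,2-dimethyl-6-(3-methylbut-2-en-1-yl)-5,8-dioxo-2H-chromen-7-yl ester of acid 18 (acyloxyquinone)
Conditions: DCC, DMAP (cat.), CH2Cl2, 0 °C to 23 °C
Reagents that add atoms: none
Why: Steglich-type carbodiimide coupling in which the hydroxyquinone, a vinylogous carboxylic acid, is O-acylated to a vinylogous mixed anhydride; the two tertiary hydroxyls of 18 are too hindered to compete.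

Step 19
Reactants: 26 acyloxyquinone
Product: 28 target CNP0222516.1, via quinone ether acid 27 (not isolated)
Conditions: Et3N (1.5 equiv), CH2Cl2, 0 °C to 23 °C; then AcOH (5 equiv), 23 °C to 40 °C
Reagents that add atoms: none
Why: Proposed new method: Et3N makes a little of the bridgehead alkoxide, which adds 6-exo-trig to the acyloxy-bearing quinone carbon, and the resulting enolate expels the carboxylate (addition–elimination) to give 27; on acidification the carboxylic acid adds back to the same, now alkoxy-substituted, quinone carbon (6-exo-trig oxa-Michael) and the dienol ketonises to the C–H form, which closes the spiro 1,3-dioxin-4-one. The closest known reactions are nucleophilic vinylic substitution on 2-acyloxy- and 2-halo-1,4-quinones and intramolecular oxa-Michael lactonisation of carboxylic acids onto enones; both new stereocentres (spiro carbon and prenyl-bearing CH) should settle under thermodynamic control because ring opening and enolisation are reversible.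

**Compound list**

1 | 4,4-dimethoxycyclohexa-2,5-dien-1-one | COC1(OC)C=CC(=O)C=C1 | starting material
2 | potassium isopropenyltrifluoroborate | [K+].CC(=C)[B-](F)(F)F | starting material
3 | (5S)-4,4-dimethoxy-5-(prop-1-en-2-yl)cyclohex-2-en-1-one | O=C1C[C@@H](C(C)=C)C(OC)(OC)C=C1 | intermediate
4 | bis-hydroperoxide: (5S)-2-hydroperoxy-5-(2-hydroperoxypropan-2-yl)-4,4-dimethoxycyclohexan-1-one | O=C1C[C@@H](C(C)(C)OO)C(OC)(OC)CC1OO | intermediate (not isolated)
5 | (5S)-2-hydroxy-5-(2-hydroxypropan-2-yl)-4,4-dimethoxycyclohexan-1-one | O=C1C[C@@H](C(C)(C)O)C(OC)(OC)CC1O | intermediate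
6 | (5S)-5-(2-hydroxypropan-2-yl)-2,4,4-trimethoxycyclohexan-1-one | O=C1C[C@@H](C(C)(C)O)C(OC)(OC)CC1OC | intermediate
7 | (5S)-2,4,4-trimethoxy-5-[2-(triethylsilyloxy)propan-2-yl]cyclohexan-1-one | O=C1C[C@@H](C(C)(C)O[Si](CC)(CC)CC)C(OC)(OC)CC1OC | intermediate
8 | (5S)-2-methoxy-5-[2-(triethylsilyloxy)propan-2-yl]cyclohexane-1,4-dione | O=C1C[C@@H](C(C)(C)O[Si](CC)(CC)CC)C(=O)CC1OC | intermediate
9 | (5S)-1,4-bis(tert-butyldimethylsilyloxy)-2-methoxy-5-[2-(triethylsilyloxy)propan-2-yl]cyclohexa-1,3-diene | COC1=C(O[Si](C)(C)C(C)(C)C)C[C@@H](C(C)(C)O[Si](CC)(CC)CC)C(O[Si](C)(C)C(C)(C)C)=C1 | intermediate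
10 | methyl propiolate | C#CC(=O)OC | starting material
11 | methyl 1,4-bis(tert-butyldimethylsilyloxy)-5-methoxy-7-[2-(triethylsilyloxy)propan-2-yl]bicyclo[2.2.2]octa-2,5-diene-2-carboxylate | COC(=O)C1=C[C@]2(O[Si](C)(C)C(C)(C)C)C[C@@H](C(C)(C)O[Si](CC)(CC)CC)[C@@]1(O[Si](C)(C)C(C)(C)C)C=C2OC | intermediate
12 | methyl 1,4-bis(tert-butyldimethylsilyloxy)-7-(2-hydroxypropan-2-yl)-5-oxobicyclo[2.2.2]oct-2-ene-2-carboxylate | COC(=O)C1=C[C@]2(O[Si](C)(C)C(C)(C)C)C[C@@H](C(C)(C)O)[C@@]1(O[Si](C)(C)C(C)(C)C)CC2=O | intermediate
13 | prenyl bromide (1-bromo-3-methylbut-2-ene) | CC(C)=CCBr | starting material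
14 | methyl 1,4-bis(tert-butyldimethylsilyloxy)-7-(2-hydroxypropan-2-yl)-6-(3-methylbut-2-en-1-yl)-5-oxobicyclo[2.2.2]oct-2-ene-2-carboxylate (C6 epimers) | COC(=O)C1=C[C@]2(O[Si](C)(C)C(C)(C)C)C[C@@H](C(C)(C)O)[C@@]1(O[Si](C)(C)C(C)(C)C)C(CC=C(C)C)C2=O | intermediate
15 | methyl 1,4-bis(tert-butyldimethylsilyloxy)-6-(3-methylbut-2-en-1-yl)-5-(trimethylsilyloxy)-7-[2-(trimethylsilyloxy)propan-2-yl]bicyclo[2.2.2]octa-2,5-diene-2-carboxylate | COC(=O)C1=C[C@]2(O[Si](C)(C)C(C)(C)C)C[C@@H](C(C)(C)O[Si](C)(C)C)[C@@]1(O[Si](C)(C)C(C)(C)C)C(CC=C(C)C)=C2O[Si](C)(C)C | intermediate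
16 | methyl 1,7-bis(tert-butyldimethylsilyloxy)-5,5-dimethyl-3-(3-methylbut-2-en-1-yl)-2-oxo-4-oxatricyclo[4.3.1.0^3,7]dec-8-ene-8-carboxylate | COC(=O)C1=C[C@]3(O[Si](C)(C)C(C)(C)C)C[C@H]4C(C)(C)O[C@@](CC=C(C)C)(C3=O)[C@@]14O[Si](C)(C)C(C)(C)C | intermediate
17 | 1,7-bis(tert-butyldimethylsilyloxy)-5,5-dimethyl-3-(3-methylbut-2-en-1-yl)-2-oxo-4-oxatricyclo[4.3.1.0^3,7]dec-8-ene-8-carboxylic acid | OC(=O)C1=C[C@]3(O[Si](C)(C)C(C)(C)C)C[C@H]4C(C)(C)O[C@@](CC=C(C)C)(C3=O)[C@@]14O[Si](C)(C)C(C)(C)C | intermediate
18 | 1,7-dihydroxy-5,5-dimethyl-3-(3-methylbut-2-en-1-yl)-2-oxo-4-oxatricyclo[4.3.1.0^3,7]dec-8-ene-8-carboxylic acid | OC(=O)C1=C[C@]3(O)C[C@H]4C(C)(C)O[C@@](CC=C(C)C)(C3=O)[C@@]14O | intermediate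
19 | 2,6-dimethoxy-1,4-benzoquinone | COC1=CC(=O)C=C(OC)C1=O | starting material
20 | 2-hydroxy-6-methoxy-1,4-benzoquinone | COC1=CC(=O)C=C(O)C1=O | intermediate
21 | 3-methylbut-2-enal | CC(C)=CC=O | starting material
22 | oxatriene: 5-methoxy-3-(3-methylbut-2-en-1-ylidene)cyclohex-5-ene-1,2,4-trione | COC1=CC(=O)C(=CC=C(C)C)C(=O)C1=O | intermediate (not isolated)
23 | 7-methoxy-2,2-dimethyl-2H-chromene-5,8-dione | COC1=CC(=O)C2=C(OC(C)(C)C=C2)C1=O | intermediate
24 | 7-hydroxy-2,2-dimethyl-2H-chromene-5,8-dione | OC1=CC(=O)C2=C(OC(C)(C)C=C2)C1=O | intermediate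
25 | 7-hydroxy-2,2-dimethyl-6-(3-methylbut-2-en-1-yl)-2H-chromene-5,8-dione | CC(C)=CCC1=C(O)C(=O)C2=C(C=CC(C)(C)O2)C1=O | intermediate
26 | acyloxyquinone: 2,2-dimethyl-6-(3-methylbut-2-en-1-yl)-5,8-dioxo-2H-chromen-7-yl ester of acid 18 | CC(C)=CCC1=C(OC(=O)C3=C[C@]4(O)C[C@H]5C(C)(C)O[C@@](CC=C(C)C)(C4=O)[C@@]35O)C(=O)C2=C(C=CC(C)(C)O2)C1=O | intermediate
27 | quinone ether acid: acid 18 with its C7 oxygen bonded to C7 of the 2,2-dimethyl-6-prenyl-2H-chromene-5,8-dione | CC(C)=CCC1=C(O[C@]34C(C(=O)O)=C[C@]5(O)C[C@H]3C(C)(C)O[C@@]4(CC=C(C)C)C5=O)C(=O)C2=C(C=CC(C)(C)O2)C1=O | intermediate (not isolated)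
28 | CNP0222516.1: spiro 1,3-dioxin-4-one joining the caged tetrahydrofuran-bridged bicyclooctenone to the prenylated 2H-chromene-5,8-dione ring | CC(C)=CC[C@H]1C(=O)C2=C(OC(C)(C)C=C2)C(=O)[C@@]12OC(=O)C1=C[C@]3(O)C[C@H]4C(C)(C)O[C@@](CC=C(C)C)(C3=O)[C@@]14O2 | target

**Count and risks**

Total steps: 19. Longest linear sequence: 15 steps (steps 1–13, 18 and 19); the quinone branch (steps 14–17) has four steps.

Steps most likely to fail:

1. Step 19. The hindered bridgehead alkoxide may add too slowly; the closure may stop at the open quinone ether acid because the fully conjugated quinone is favoured; or the equilibrium may show too little bias between the spiro and CH epimers. Fallback by known chemistry, setting out from 27 (isolated after the base stage): Na2S2O4 reduces the quinone to the hydroquinone acid F1. The less hindered phenol, between the prenyl carbon and the chromene carbon, is silylated with t-BuMe2SiCl/imidazole to the mono-silyl ether F2. PhI(OAc)2 then effects a Wessely-type oxidative dearomatisation of the remaining 2-alkoxyphenol, in which the tethered carboxylic acid adds to the alkoxy-bearing ortho carbon and gives the spiro acylal as its silyl dienol ether F3. HF·pyridine removes the silyl group and ketonisation of the dienol returns the route to 28.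

2. Step 11. The electron-rich bridgehead bond next to the activated carbon may shift (semipinacol-type ring contraction), a ligand may be transferred from iodine instead of the ether closing, or the prenyl alkene may be oxidised. Fallback, setting out from 15: N-bromosuccinimide at −78 °C brominates the silyl enol ether from the open face, anti to the arm, to give the α-bromo ketone F4. AgOSO2CF3 with 2,6-di-tert-butylpyridine then abstracts bromide, and the arm's silyl ether oxygen closes the tetrahydrofuran from the arm face with loss of the trimethylsilyl group, rejoining the route at 16.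

3. Step 7. Regiocontrol may erode if crowding twists the methoxy group out of conjugation, or the adduct may lose its saturated bridge and aromatise at the temperature needed for the alkynoate to react. Fallback within the same disconnection, setting out from 9: methyl 2-chloroacrylate, an alkene surrogate of the alkynoate, should add with the same orientation (its CH2 to the methoxy-flanked terminus) at or below 60 °C, forming the same two bonds and the same ring and giving the chloro ester adduct F5, a bicyclooctene that cannot aromatise by bridge extrusion. DBU then removes HCl by syn-elimination across the eclipsed bridge, where the only β-hydrogens sit, and the route is rejoined at 11.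

**Further compounds**

F1 | step 19 | hydroquinone acid | CC(C)=CCc1c(O[C@]34C(C(=O)O)=C[C@]5(O)C[C@H]3C(C)(C)O[C@@]4(CC=C(C)C)C5=O)c(O)c2OC(C)(C)C=Cc2c1O
F2 | step 19 | mono-silyl ether | CC(C)=CCc1c(O[C@]34C(C(=O)O)=C[C@]5(O)C[C@H]3C(C)(C)O[C@@]4(CC=C(C)C)C5=O)c(O)c2OC(C)(C)C=Cc2c1O[Si](C)(C)C(C)(C)C
F3 | step 19 | silyl dienol ether | CC(C)=CCC1=C(O[Si](C)(C)C(C)(C)C)C2=C(OC(C)(C)C=C2)C(=O)[C@@]12OC(=O)C1=C[C@]3(O)C[C@H]4C(C)(C)O[C@@](CC=C(C)C)(C3=O)[C@@]14O2
F4 | step 11 | α-bromo ketone | COC(=O)C1=C[C@]2(O[Si](C)(C)C(C)(C)C)C[C@@H](C(C)(C)O[Si](C)(C)C)[C@@]1(O[Si](C)(C)C(C)(C)C)[C@@](Br)(CC=C(C)C)C2=O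
F5 | step 7 | chloro ester adduct | COC(=O)C1(Cl)C[C@]2(O[Si](C)(C)C(C)(C)C)C[C@@H](C(C)(C)O[Si](CC)(CC)CC)[C@@]1(O[Si](C)(C)C(C)(C)C)C=C2OC
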